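## Structural features

The target is a 1-aryl-1,2-dihydronaphthalene. Ring A (C4a, C5–C8, C8a) is aromatic, carries methoxy groups at C6 and C7, and is fused through C4a–C8a to the partly saturated ring B (C1–C4); a 3,4-dimethoxyphenyl group is attached at C1. Ring B holds the only two stereocentres, C1 (R, aryl) and C2 (S, methyl). They are adjacent and trans, and sit next to the trisubstituted C3=C4 alkene, which bears the second methyl group and is conjugated with ring A. Ring B has no heteroatom, so once the ring exists neither centre can be set by carbonyl- or hydroxyl-directed methods. The fragile points are the doubly benzylic C1–H, the ease with which acid can move the alkene towards C1=C2 (which would erase both centres), and oxidative aromatisation of ring B; the electron-rich arenes also restrict the choice of oxidants. The real difficulty is the trans C1/C2 pair in one absolute configuration, together with a late and regiodefined introduction of C3=C4. Ring A is a 1,2,4,5-tetrasubstituted benzene with C5 and C8 unsubstituted. It can therefore be assembled from three alkynes: two terminal alkynes at the ends of the chain C1–C2–C3–C4 (they become C8a/C8 and C4a/C5), and a C6≡C7 alkyne carrying two boron atoms as masked methoxy groups. The key step uses this, and it allows both stereocentres to be made on an open chain before any ring is closed.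

## Logic of the disconnections

**23 ⇒ 22.** No skeletal bond is cut; the C3=C4 π bond is traced back to a C3–OH and a C4–H. The reason is that C3 then becomes the carbon of a ketone addition in the open chain, and both carbinol epimers converge. The gain is that no alkene geometry or position has to be carried through the synthesis. The demand is an elimination that removes a benzylic C4 hydrogen, not the C2 hydrogen, without free acid.

**22 ⇒ 21 ⇒ 20.** The two O–CH3 bonds at C6 and C7 are cut, and the two aryl C–O bonds are then traced back to aryl C–B bonds. An alkyne bearing two oxygen atoms is not a practical cyclotrimerisation partner, whereas the diboryl alkyne is stable, hindered and symmetrical. The gain is that both ring A substituents come from one reagent. The demand is oxidation of both C–B bonds without destroying the catechol, and methylation of the phenols only.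

**20 ⇒ 18 + 19.** Three bonds of ring A are cut: C4a–C8a, C5–C6 and C7–C8. Both rings disappear at once, leaving an acyclic 1,7-diyne that carries both stereocentres on its four-atom tether. The demand is cross-selectivity over diyne self-reaction, and a catalyst that tolerates a free tertiary alcohol and does not touch the sp3 centres.

**18 ⇒ 15 + 16.** The bond between the carbinol carbon and the propargylic CH2 of the second alkyne is cut. This removes one alkyne and the uncontrolled carbinol centre and leaves a methyl ketone. The forward step needs a nucleophile that is not basic enough to enolise the ketone, and that transfers a propargyl and not an allenyl group.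

**15 ⇒ 13.** The acyl–CH3 bond is cut, leading back to the carboxylic acid, which is the oxidation level that auxiliary cleavage delivers. The demand is a single addition of a methyl nucleophile with no enolisable carbonyl present while base is in the flask.

**13 ⇒ 10 ⇒ 9.** No skeletal bond is cut. The acid goes back to the N-acyl oxazolidinone, the alkyne C–H to a C–Si bond, and the alkyne to its dicobalt complex. These three groups are what makes the next disconnection selective. The forward steps need exocyclic imide cleavage and a mild decomplexation.

**9 ⇒ 6 + 7.** The bond between the two stereogenic carbons is cut. It is the only bond whose formation can set both centres in one event: a chiral propionate enolate attacks a cobalt-stabilised, aryl-substituted propargylic cation. A catalytic propargylic alkylation of an aldehyde enamine would be shorter, but it leaves the methyl-bearing centre weakly controlled and epimerisable at two later stages. The gain is one purchased chiral imide and one racemic electrophile. The demand is syn relative topicity and control of the enolate face.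

**6 ⇒ 5 ⇒ 1 + 2.** The metal is removed, then the bond between the carbinol carbon and the alkyne and the ester C–O bond are cut. This ends at an aromatic aldehyde and a silylated acetylene. The centre made here is racemic on purpose, because it is ionised later.

## Other disconnections considered

**Alternative 1:** The cut runs through C4a–C5 and C8–C8a. Ring A is taken off as 2,3-dimethoxybuta-1,3-diene A3, and ring B remains as the enone (4R,5S,6R)-4-(3,4-dimethoxyphenyl)-5,6-dimethylcyclohex-2-en-1-one A2.

- Forward: a Diels–Alder addition of A3 to the C=C of A2, anti to the aryl group, would give the cis-fused hexahydronaphthalenone A1. Dehydrogenation of its bis(enol ether) ring would make ring A; reduction of the ketone at C4 and loss of water would give C3=C4.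
- In its favour: the diene delivers both ring A methoxy groups at the final oxidation level, so no C–B oxidation or methylation is needed. On this point it is the better plan. The alkene is placed without ambiguity, because the leaving hydroxyl sits on benzylic C4 and C3–H is the only β-hydrogen. This is also better than the three-way choice in step 11.
- Against it here: A2 is a branched, unactivated dienophile and A3 is an acid-labile enol ether, so the Lewis acid the addition would need also destroys the diene. A2 must first be made as one enantiomer with three contiguous centres, one of which is later discarded. Aromatisation of A1 removes four hydrogens beside an enolisable ketone and can run on to a naphthol.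
- Comparison: on structure it handles the oxygen pattern and the alkene better but carries a disposable stereocentre. On mechanism it depends on substrate-controlled facial and endo selectivity of a sluggish cycloaddition, whereas step 8 involves no stereochemical event. On step economy the two are about equal once the synthesis of A2 is counted (an estimate).

**Alternative 2:** The cut is the single bond C2–C3 of ring B. It leads back to the diester methyl (3R)-3-(3,4-dimethoxyphenyl)-3-[4,5-dimethoxy-2-(3-methoxy-3-oxopropyl)phenyl]propanoate A5.

- Forward: double deprotonation of A5 and oxidation of the bis-enolate (CuCl2 or iodine) would join the two α-carbons and close ring B to the trans,trans diester A4.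
- In its favour: both arenes are bought with their methoxy groups. C1 can be set in A5 by asymmetric conjugate arylation of a cinnamate. The key step itself creates C2 under control of C1, without an auxiliary; step 8 creates no stereocentre. On these points it equals or betters the chosen plan.
- Against it here: A4 has esters where the target has methyl groups, and a stereocentre at C3 where the target has an sp2 carbon. Both esters must be taken down to methyl. C3=C4 must be made by a separate dehydrogenation, after which one deoxygenation is allylic and can transpose the alkene. The oxidant can also attack the electron-rich arenes.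
- Comparison: on structure it builds a centre it must destroy and oxidation levels it must remove. On mechanism both plans use a tether to make ring closure intramolecular; the alternative gains real diastereocontrol, the chosen plan needs none. On step economy it is clearly longer after the key step (an estimated six or more operations against three).

**Alternative 3:** Two bonds of ring B are cut, C1–C2 and C3–C4, giving 2-(3,4-dimethoxybenzyl)-4,5-dimethoxybenzaldehyde A7 and methyl (E)-but-2-enoate A8.

- Forward: irradiation of A7 would generate its transient ortho-quinodimethane enol, which adds A8 in a [4+2] sense to give the tetralol ester A6, with ring B and four stereocentres formed in one step.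
- In its favour: it is the most convergent plan; both arenes carry their methoxy groups from the start; and the β-hydroxy ester of A6 can lose water only towards C3=C4. On convergence, on ring A and on alkene placement it is better than the chosen plan.
- Against it here: the target is one enantiomer, and a photoenol addition to a simple, non-chelating crotonate has no dependable source of absolute control. The crotonate is a slow partner for a short-lived dienol that reverts to A7. The aryl/methyl relation depends on dienol geometry as well as endo selectivity. The ester must still become the C3 methyl through an allylic alcohol, with risk of transposition.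
- Comparison: on structure it gives the whole skeleton at once but with an ester and a hydroxyl to remove. On mechanism its stereochemistry is set in a photochemical step that is hard to steer, whereas the chosen plan sets both centres in the ground state with an auxiliary. On step economy it would be shorter in the racemic series and loses that advantage only when a resolution or chiral controller is added.

Key step: step 8

Remark on numbering: ring atoms in the discussion carry the numbering of the target (C1 aryl-bearing, C2 methyl-bearing, C3=C4, ring A = C4a–C8a); tetralin intermediates are named with the carbinol carbon as C2.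

Remark on descriptors: the (3S,4S) diyne maps onto (1R,2S) in the target (syn in the open chain becomes trans in the ring). The silylated intermediates are (3R) at the aryl-bearing carbon only because the silylalkynyl group outranks the aryl group; the geometry is unchanged.

Assumption: the Z-boron enolate 8 is taken to react with the cobalt-stabilised cation in its boron-chelated form, on the face opposite the benzyl group (the facial sense of alkylations of such imide enolates). This is why the (R)-auxiliary is specified. The propargylic acetate is assumed to ionise under Bu2BOTf as the corresponding methyl ether does.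

## Route

Step 1
Reactants: 1 veratraldehyde (3,4-dimethoxybenzaldehyde); 2 trimethylsilylacetylene
Product: 5 rac-1-(3,4-dimethoxyphenyl)-3-(trimethylsilyl)prop-2-yn-1-yl acetate, via lithium (trimethylsilyl)acetylide 3 (not isolated), via lithium propargylic alkoxide 4 (not isolated)
Conditions: 2, n-BuLi, THF, −78 °C; 1, −78 → 0 °C; then Ac2O, 0 °C → rt
Reagents that add atoms: acetic anhydride, CC(=O)OC(C)=O
Why: 1,2-addition of a lithium acetylide to an aromatic aldehyde, with acetylation of the lithium alkoxide in the same flask. The new centre is racemic, which is acceptable because it is ionised in step 3; the silyl cap adds bulk that should help the syn selectivity there.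

Step 2
Reactants: 5 rac-1-(3,4-dimethoxyphenyl)-3-(trimethylsilyl)prop-2-yn-1-yl acetate
Product: 6 hexacarbonyldicobalt complex of 5 (μ-alkyne Co2(CO)6 cluster; racemic)
Conditions: Co2(CO)8 (1.05 equiv), CH2Cl2, rt; filtered through Celite and used directly
Reagents that add atoms: Co2(CO)8 (octacarbonyldicobalt), O=C=[Co](=C=O)(=C=O)(=C=O)[Co](=C=O)(=C=O)(=C=O)=C=O
Why: Alkyne complexation: the alkyne displaces two CO ligands of zerovalent Co2(CO)8 to give the μ-alkyne cluster. The cluster is what stabilises the propargylic cation and blocks allene formation in step 3.

Step 3
Reactants: 7 (R)-4-benzyl-3-propionyl-1,3-oxazolidin-2-one; 6 hexacarbonyldicobalt complex of 5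
Product: 9 hexacarbonyldicobalt complex of (4R)-4-benzyl-3-[(2S,3R)-3-(3,4-dimethoxyphenyl)-2-methyl-5-(trimethylsilyl)pent-4-ynoyl]-1,3-oxazolidin-2-one, via dibutylboron Z-enolate 8 (not isolated)
Conditions: 7 (1.3 equiv), Bu2BOTf (2.5 equiv), i-Pr2NEt (1.5 equiv), CH2Cl2, −78 → 0 °C; then 6, −78 → 0 °C; aq. NaHCO3
Reagents that add atoms: none
Why: Nicholas reaction with a chiral boron enolate: excess Bu2BOTf ionises the acetate to the cluster-stabilised propargylic cation, which is captured by Z-enolate 8 through an open transition state. The enolate reacts on the face opposite the benzyl group, which sets the methyl-bearing carbon as (S). The open transition state prefers the syn arrangement of methyl and aryl, reinforced by the bulky silyl-capped cluster, and this sets the aryl-bearing carbon.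

Step 4
Reactants: 9 hexacarbonyldicobalt complex of the silylalkynyl imide
Product: 10 (4R)-4-benzyl-3-[(2S,3R)-3-(3,4-dimethoxyphenyl)-2-methyl-5-(trimethylsilyl)pent-4-ynoyl]-1,3-oxazolidin-2-one
Conditions: Fe(NO3)3·9H2O, EtOH, 0 °C → rt
Reagents that add atoms: none
Why: Oxidative decomplexation: trivalent iron oxidises the dicobalt cluster and releases the alkyne and CO. The imide, the silane, the aryl ethers and both stereocentres should not be affected at this temperature.

Step 5
Reactants: 10 (4R)-4-benzyl-3-[(2S,3R)-3-(3,4-dimethoxyphenyl)-2-methyl-5-(trimethylsilyl)pent-4-ynoyl]-1,3-oxazolidin-2-one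
Product: 13 (2S,3S)-3-(3,4-dimethoxyphenyl)-2-methylpent-4-ynoic acid, via lithium peroxycarboxylate 11 (not isolated), via lithium silylalkynoate 12 (not isolated)
Conditions: LiOH, H2O2, THF/H2O, 0 °C; aq. Na2SO3; then K2CO3, MeOH, rt; 1 M HCl
Reagents that add atoms: hydrogen peroxide, OO
Why: Hydroperoxide cleavage of the N-acyl oxazolidinone at the exocyclic carbonyl, reduction of the peracid salt by sulfite, then protodesilylation of the alkynylsilane by methanolic carbonate in the same flask. A carboxylate is not enolised by these bases, so neither stereocentre is at risk, and the auxiliary is recovered.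

Step 6
Reactants: 13 (2S,3S)-3-(3,4-dimethoxyphenyl)-2-methylpent-4-ynoic acid
Product: 15 (3S,4S)-4-(3,4-dimethoxyphenyl)-3-methylhex-5-yn-2-one, via trilithium gem-diolate 14 (not isolated)
Conditions: MeLi (3.3 equiv), THF, −78 → 0 °C; inverse quench into cold aq. NH4Cl
Reagents that add atoms: methyllithium, [Li]C
Why: Ketone synthesis from a carboxylic acid and an organolithium: two equivalents deprotonate the acid and the alkyne, the third adds to the lithium carboxylate. The gem-diolate 14 cannot add again and releases the ketone only on quench. No enolisable carbonyl is present while base is in the flask, so the α-methyl centre should keep its configuration.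

Step 7
Reactants: 15 (3S,4S)-4-(3,4-dimethoxyphenyl)-3-methylhex-5-yn-2-one; 16 propargyl bromide (3-bromoprop-1-yne)
Product: 18 (3S,4S)-3-(3,4-dimethoxyphenyl)-4,5-dimethylocta-1,7-diyn-5-ol (mixture of C5 epimers), via allenylzinc bromide 17 (not isolated)
Conditions: 16, Zn dust, THF, 0 °C; then 15, 0 °C → rt; aq. NH4Cl
Reagents that add atoms: none
Why: Barbier-type propargylation: zinc inserts into 16, and the allenylzinc species adds to the ketone through a cyclic SE2' transition state to give the homopropargylic tertiary alcohol. The organozinc is too weakly basic to enolise the ketone or deprotonate the alkyne. The new carbinol centre is uncontrolled, which is harmless because it becomes sp2 in step 11.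

Step 8
Reactants: 18 (3S,4S)-3-(3,4-dimethoxyphenyl)-4,5-dimethylocta-1,7-diyn-5-ol (mixture of C5 epimers); 19 1,2-bis(4,4,5,5-tetramethyl-1,3,2-dioxaborolan-2-yl)ethyne
Product: 20 (3S,4R)-4-(3,4-dimethoxyphenyl)-2,3-dimethyl-6,7-bis(4,4,5,5-tetramethyl-1,3,2-dioxaborolan-2-yl)-1,2,3,4-tetrahydronaphthalen-2-ol (mixture of C2 epimers)
Conditions: CpCo(CO)2 (20 mol %), 19 (3 equiv), degassed toluene, reflux, hν (visible lamp), 18 added slowly by syringe pump
Reagents that add atoms: none
Why: Cobalt-mediated [2+2+2] alkyne cyclotrimerisation; the closest known case is the co-cyclisation of 1,7-diynes with hindered alkynylboronates or bis(silyl)acetylenes to benzo-fused six-membered rings. Light and heat remove CO from CpCo(CO)2; the CpCo fragment (monovalent cobalt) binds both terminal alkynes of 18 and couples them oxidatively to a metallacyclopentadiene (trivalent cobalt). This intramolecular C–C coupling forms C4a–C8a and closes ring B as a six-membered carbocycle fused to the metallacycle. Coordination and insertion of 19, followed by reductive elimination, forms C5–C6 and C7–C8 and closes ring A as the benzene ring in an intermolecular two-bond closure that returns the CpCo fragment. No stereocentre is created; the two existing centres lie on the sp3 tether, are never bonded to the metal, and the medium is neutral, so their configuration should be retained. Regiochemistry does not arise because 19 is symmetrical, which places the two boron atoms on the adjacent carbons C6 and C7. The selectivity needed is cross- over homo-cyclotrimerisation: the four-atom tether makes diyne coupling intramolecular and fast, 19 is too hindered to trimerise with itself, and slow addition of 18 into an excess of 19 suppresses diyne oligomerisation. The free tertiary hydroxyl and the aryl ethers are spectators for this late-metal catalyst.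

Step 9
Reactants: 20 (3S,4R)-4-(3,4-dimethoxyphenyl)-2,3-dimethyl-6,7-bis(4,4,5,5-tetramethyl-1,3,2-dioxaborolan-2-yl)-1,2,3,4-tetrahydronaphthalen-2-ol (mixture of C2 epimers)
Product: 21 (3S,4R)-4-(3,4-dimethoxyphenyl)-2,3-dimethyl-1,2,3,4-tetrahydronaphthalene-2,6,7-triol (mixture of C2 epimers)
Conditions: NaBO3·4H2O, THF/H2O (1:1), rt, Ar; then 1 M HCl to pH 4; crude product taken on at once
Reagents that add atoms: NaBO3·4H2O (sodium perborate tetrahydrate), [Na+].[O-]OB=O.O.O.O.O
Why: Oxidation of aryl C–B bonds: the peroxy anion adds to boron, the aryl group migrates from boron to oxygen at the same ring carbon, and hydrolysis gives the phenol. Buffered perborate at room temperature should spare the tertiary alcohol, the benzylic C–H bonds and the stereocentres.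

Step 10
Reactants: 21 (3S,4R)-4-(3,4-dimethoxyphenyl)-2,3-dimethyl-1,2,3,4-tetrahydronaphthalene-2,6,7-triol (mixture of C2 epimers)
Product: 22 (3S,4R)-4-(3,4-dimethoxyphenyl)-6,7-dimethoxy-2,3-dimethyl-1,2,3,4-tetrahydronaphthalen-2-ol (mixture of C2 epimers)
Conditions: MeI, K2CO3, acetone, reflux, Ar
Reagents that add atoms: iodomethane, CI
Why: Williamson etherification: carbonate deprotonates only the two phenols, and the catecholate is methylated quickly, while the tertiary alcohol stays free. Working under argon limits air oxidation of the catechol.

Step 11
Reactants: 22 (3S,4R)-4-(3,4-dimethoxyphenyl)-6,7-dimethoxy-2,3-dimethyl-1,2,3,4-tetrahydronaphthalen-2-ol (mixture of C2 epimers)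
Product: 23 (1R,2S)-1-(3,4-dimethoxyphenyl)-6,7-dimethoxy-2,3-dimethyl-1,2-dihydronaphthalene
Conditions: Burgess reagent (Et3N+–SO2–N−–CO2Me inner salt), toluene, 60 °C
Reagents that add atoms: none
Why: Burgess dehydration: the tertiary hydroxyl is converted into a sulfamate ester that eliminates thermally under neutral conditions. The hydrogen lost should be a benzylic C4 hydrogen, the most acidic β-hydrogen and the only one that gives an alkene conjugated with ring A; both carbinol epimers have such a hydrogen and converge on 23. The absence of free acid avoids migration of the alkene towards C1 and epimerisation at C2.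

## Compound list

1 | veratraldehyde (3,4-dimethoxybenzaldehyde) | COc1ccc(C=O)cc1OC | starting material
2 | trimethylsilylacetylene | C#C[Si](C)(C)C | starting material
3 | lithium (trimethylsilyl)acetylide (not isolated) | [Li]C#C[Si](C)(C)C | intermediate
4 | lithium 1-(3,4-dimethoxyphenyl)-3-(trimethylsilyl)prop-2-yn-1-olate, racemic (not isolated) | [Li]OC(C#C[Si](C)(C)C)c1ccc(OC)c(OC)c1 | intermediate
5 | rac-1-(3,4-dimethoxyphenyl)-3-(trimethylsilyl)prop-2-yn-1-yl acetate | CC(=O)OC(C#C[Si](C)(C)C)c1ccc(OC)c(OC)c1 | intermediate
6 | hexacarbonyldicobalt complex of 5 (μ-alkyne Co2(CO)6 cluster, racemic) | CC(=O)OC(c1ccc(OC)c(OC)c1)C12[Co]3(=C=O)(=C=O)(=C=O)[Co]1(=C=O)(=C=O)(=C=O)C23[Si](C)(C)C | intermediate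
7 | (R)-4-benzyl-3-propionyl-1,3-oxazolidin-2-one | CCC(=O)N1[C@H](Cc2ccccc2)COC1=O | starting material
8 | dibutylboron (Z)-enolate of 7 (not isolated) | C/C=C(\OB(CCCC)CCCC)N1[C@H](Cc2ccccc2)COC1=O | intermediate
9 | hexacarbonyldicobalt complex of 10 (μ-alkyne Co2(CO)6 cluster) | C[Si](C)(C)C12[Co]3(=C=O)(=C=O)(=C=O)[Co]1(=C=O)(=C=O)(=C=O)C23[C@@H](c1ccc(OC)c(OC)c1)[C@H](C)C(=O)N1[C@H](Cc2ccccc2)COC1=O | intermediate
10 | (4R)-4-benzyl-3-[(2S,3R)-3-(3,4-dimethoxyphenyl)-2-methyl-5-(trimethylsilyl)pent-4-ynoyl]-1,3-oxazolidin-2-one | C[Si](C)(C)C#C[C@@H](c1ccc(OC)c(OC)c1)[C@H](C)C(=O)N1[C@H](Cc2ccccc2)COC1=O | intermediate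
11 | lithium (2S,3R)-3-(3,4-dimethoxyphenyl)-2-methyl-5-(trimethylsilyl)pent-4-yneperoxoate (not isolated) | C[Si](C)(C)C#C[C@@H](c1ccc(OC)c(OC)c1)[C@H](C)C(=O)OO[Li] | intermediate
12 | lithium (2S,3R)-3-(3,4-dimethoxyphenyl)-2-methyl-5-(trimethylsilyl)pent-4-ynoate (not isolated) | C[Si](C)(C)C#C[C@@H](c1ccc(OC)c(OC)c1)[C@H](C)C(=O)O[Li] | intermediate
13 | (2S,3S)-3-(3,4-dimethoxyphenyl)-2-methylpent-4-ynoic acid | C#C[C@@H](c1ccc(OC)c(OC)c1)[C@H](C)C(=O)O | intermediate
14 | trilithium gem-diolate acetylide formed from 13 and MeLi (not isolated) | [Li]C#C[C@@H](c1ccc(OC)c(OC)c1)[C@H](C)C(C)(O[Li])O[Li] | intermediate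
15 | (3S,4S)-4-(3,4-dimethoxyphenyl)-3-methylhex-5-yn-2-one | C#C[C@@H](c1ccc(OC)c(OC)c1)[C@H](C)C(C)=O | intermediate
16 | propargyl bromide (3-bromoprop-1-yne) | C#CCBr | starting material
17 | allenylzinc bromide (propa-1,2-dienylzinc bromide, not isolated) | C=C=C[Zn]Br | intermediate
18 | (3S,4S)-3-(3,4-dimethoxyphenyl)-4,5-dimethylocta-1,7-diyn-5-ol (mixture of C5 epimers) | C#C[C@@H](c1ccc(OC)c(OC)c1)[C@H](C)C(C)(O)CC#C | intermediate
19 | 1,2-bis(4,4,5,5-tetramethyl-1,3,2-dioxaborolan-2-yl)ethyne | CC1(C)OB(OC1(C)C)C#CB1OC(C)(C)C(C)(C)O1 | starting material
20 | (3S,4R)-4-(3,4-dimethoxyphenyl)-2,3-dimethyl-6,7-bis(4,4,5,5-tetramethyl-1,3,2-dioxaborolan-2-yl)-1,2,3,4-tetrahydronaphthalen-2-ol (mixture of C2 epimers) | COc1ccc([C@@H]2c3cc(B4OC(C)(C)C(C)(C)O4)c(B4OC(C)(C)C(C)(C)O4)cc3CC(C)(O)[C@H]2C)cc1OC | intermediate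
21 | (3S,4R)-4-(3,4-dimethoxyphenyl)-2,3-dimethyl-1,2,3,4-tetrahydronaphthalene-2,6,7-triol (mixture of C2 epimers) | COc1ccc([C@@H]2c3cc(O)c(O)cc3CC(C)(O)[C@H]2C)cc1OC | intermediate
22 | (3S,4R)-4-(3,4-dimethoxyphenyl)-6,7-dimethoxy-2,3-dimethyl-1,2,3,4-tetrahydronaphthalen-2-ol (mixture of C2 epimers) | COc1ccc([C@@H]2c3cc(OC)c(OC)cc3CC(C)(O)[C@H]2C)cc1OC | intermediate
23 | (1R,2S)-1-(3,4-dimethoxyphenyl)-6,7-dimethoxy-2,3-dimethyl-1,2-dihydronaphthalene | COc1ccc([C@@H]2c3cc(OC)c(OC)cc3C=C(C)[C@H]2C)cc1OC | target

## Step count and least certain steps

Total step count: 11. Longest linear sequence: 11 steps (1 → 23); 2, 7, 16 and 19 enter as purchased reagents.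

**Step 8 (key step).** The most likely failure is poor cross-selectivity: the metallacycle from 18 may be captured by a second diyne, or the catalyst may be drained into inert cobalt–diene or cobalt–arene complexes before the hindered, electron-poor alkyne 19 inserts. The fallback delivers the third alkyne already bound to the metal. It sets out from 19, which with Co2(CO)8 in CH2Cl2 should give the hexacarbonyldicobalt complex of the diborylalkyne F1. Heating F1 with 18 in toluene or xylene (stoichiometric cobalt, no light) should form the same three bonds, and the sequence comes back to the route at 20.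

**Step 3.** The most likely failure is erosion of the syn preference, because the aryl-stabilised cation reacts through a later and looser transition state, or loss of the labile acetate by ionisation before it meets the enolate. The fallback abandons the auxiliary for catalytic control and sets out from 1:
- HC≡CMgBr, then Ac2O, should give rac-1-(3,4-dimethoxyphenyl)prop-2-yn-1-yl acetate F2.
- Propargylic alkylation of propanal with F2, co-catalysed by (CuOTf)2·C6H6 with a chiral Ph-pybox ligand and a chiral diarylprolinol silyl ether (each enantiomer chosen for the 3S and 2S centres), should give (2S,3S)-3-(3,4-dimethoxyphenyl)-2-methylpent-4-ynal F3.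
- MeMgBr should give (3S,4S)-4-(3,4-dimethoxyphenyl)-3-methylhex-5-yn-2-ol F4, at which stage diastereomers are separated.
- Dess–Martin oxidation comes back to the route at 15.

This fallback is shorter, but its control of the methyl-bearing centre is weaker and that centre passes through an epimerisable aldehyde.

**Step 6.** The most likely failure is a second addition of the methyl nucleophile after premature collapse of 14, or incomplete addition because the polylithiated salt aggregates. The fallback sets out from 13: activation with carbonyldiimidazole and MeNH(OMe)·HCl should give (2S,3S)-3-(3,4-dimethoxyphenyl)-N-methoxy-N,2-dimethylpent-4-ynamide F5. MeMgBr (excess, to cover the alkyne C–H) then gives the ketone by the Weinreb ketone synthesis and comes back to the route at 15.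

**Step 9.** The most likely failure is oxidative degradation of the very electron-rich catechol, either as it forms in the basic oxidising medium or in air during isolation. The fallback avoids the free catechol: it sets out from 20 and uses a Chan–Lam coupling with methanol (Cu(OAc)2, 4-dimethylaminopyridine, MeOH/CH2Cl2, molecular sieves, O2) to convert both C–B bonds directly into C–OMe bonds. It comes back to the route at 22 and makes no new compound (F0).

**Step 11.** The most likely failure is loss of the wrong β-hydrogen (the C2 hydrogen or a methyl hydrogen), which gives alkene isomers; loss of the C2 hydrogen would erase that stereocentre. The fallback changes the order of events so that the elimination is run while ring A is electron-poor and the benzylic C4 hydrogens are acidified by the para boryl group. It sets out from 20: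
- Burgess dehydration should give (1R,2S)-1-(3,4-dimethoxyphenyl)-2,3-dimethyl-6,7-bis(4,4,5,5-tetramethyl-1,3,2-dioxaborolan-2-yl)-1,2-dihydronaphthalene F6.
- NaBO3·4H2O should give (5R,6S)-5-(3,4-dimethoxyphenyl)-6,7-dimethyl-5,6-dihydronaphthalene-2,3-diol F7.
- MeI and K2CO3 come back to the route at 23.

## Further compounds

F1 | step 8 | hexacarbonyldicobalt complex of 1,2-bis(4,4,5,5-tetramethyl-1,3,2-dioxaborolan-2-yl)ethyne | CC1(C)OB(OC1(C)C)C12[Co]3(=C=O)(=C=O)(=C=O)[Co]1(=C=O)(=C=O)(=C=O)C23B1OC(C)(C)C(C)(C)O1
F2 | step 3 | rac-1-(3,4-dimethoxyphenyl)prop-2-yn-1-yl acetate | CC(=O)OC(C#C)c1ccc(OC)c(OC)c1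
F3 | step 3 | (2S,3S)-3-(3,4-dimethoxyphenyl)-2-methylpent-4-ynal | C#C[C@@H](c1ccc(OC)c(OC)c1)[C@H](C)C=O
F4 | step 3 | (3S,4S)-4-(3,4-dimethoxyphenyl)-3-methylhex-5-yn-2-ol (mixture of C2 epimers) | C#C[C@@H](c1ccc(OC)c(OC)c1)[C@H](C)C(C)O
F5 | step 6 | (2S,3S)-3-(3,4-dimethoxyphenyl)-N-methoxy-N,2-dimethylpent-4-ynamide | C#C[C@@H](c1ccc(OC)c(OC)c1)[C@H](C)C(=O)N(C)OC
F0 | step 9 | none | none
F6 | step 11 | (1R,2S)-1-(3,4-dimethoxyphenyl)-2,3-dimethyl-6,7-bis(4,4,5,5-tetramethyl-1,3,2-dioxaborolan-2-yl)-1,2-dihydronaphthalene | COc1ccc([C@@H]2c3cc(B4OC(C)(C)C(C)(C)O4)c(B4OC(C)(C)C(C)(C)O4)cc3C=C(C)[C@H]2C)cc1OC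
F7 | step 11 | (5R,6S)-5-(3,4-dimethoxyphenyl)-6,7-dimethyl-5,6-dihydronaphthalene-2,3-diol | COc1ccc([C@@H]2c3cc(O)c(O)cc3C=C(C)[C@H]2C)cc1OC
A1 | alternative 1 | cis-fused 4-(3,4-dimethoxyphenyl)-6,7-dimethoxy-2,3-dimethyl-3,4,4a,5,8,8a-hexahydronaphthalen-1(2H)-one (diene added anti to the aryl group) | COC1=C(OC)C[C@@H]2[C@@H](c3ccc(OC)c(OC)c3)[C@H](C)[C@@H](C)C(=O)[C@@H]2C1
A2 | alternative 1 | (4R,5S,6R)-4-(3,4-dimethoxyphenyl)-5,6-dimethylcyclohex-2-en-1-one | O=C1C=C[C@@H](c2ccc(OC)c(OC)c2)[C@H](C)[C@H]1C
A3 | alternative 1 | 2,3-dimethoxybuta-1,3-diene | C=C(OC)C(OC)=C
A4 | alternative 2 | dimethyl (1R,2S,3S)-1-(3,4-dimethoxyphenyl)-6,7-dimethoxy-1,2,3,4-tetrahydronaphthalene-2,3-dicarboxylate | COc1ccc([C@@H]2c3cc(OC)c(OC)cc3C[C@H](C(=O)OC)[C@H]2C(=O)OC)cc1OC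
A5 | alternative 2 | methyl (3R)-3-(3,4-dimethoxyphenyl)-3-[4,5-dimethoxy-2-(3-methoxy-3-oxopropyl)phenyl]propanoate | COC(=O)C[C@H](c1ccc(OC)c(OC)c1)c1cc(OC)c(OC)cc1CCC(=O)OC
A6 | alternative 3 | methyl (3S,4R)-4-(3,4-dimethoxyphenyl)-1-hydroxy-6,7-dimethoxy-3-methyl-1,2,3,4-tetrahydronaphthalene-2-carboxylate (hydroxyl, ester and aryl mutually cis, methyl trans) | COc1ccc([C@@H]2c3cc(OC)c(OC)cc3[C@H](O)[C@H](C(=O)OC)[C@H]2C)cc1OC
A7 | alternative 3 | 2-(3,4-dimethoxybenzyl)-4,5-dimethoxybenzaldehyde | COc1ccc(Cc2cc(OC)c(OC)cc2C=O)cc1OC
A8 | alternative 3 | methyl (E)-but-2-enoate | C/C=C/C(=O)OC
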